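Readings and results stem from a simulated flask from invented constants, and the scatter is random.

Charge 12 mM of substrate and 0.240 mM of capture agent in each flask, and vary the reagent. In larch the reagent charge is below the substrate charge, so there reagent is the limiting reagent.

| setting | summer | winter | larch | oak | maple |
|---|---|---|---|---|---|
| substrate | 12 mM | 12 mM | 12 mM | 12 mM | 12 mM |
| reagent | 14 mM | 40 mM | 11.0 mM | 17.0 mM | 26.0 mM |
| capture agent | 0.24 mM | 0.24 mM | 0.240 mM | 0.240 mM | 0.240 mM |
| remark | run made earlier | run made earlier |  |  |  |
| time |  |  | 10 h | 10 h | 10 h |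

| run | time / h | substrate / % | bis adduct / % |
|---|---|---|---|
| summer | 0.250 | 99.1 | 0 |
| summer | 0.833 | 96.8 | 0 |
| summer | 1.33 | 96.7 | 0 |
| summer | 2.00 | 94.1 | 0.4 |
| summer | 3.00 | 91.0 | 0 |
| summer | 4.00 | 87.9 | 0.5 |
| summer | 5.00 | 85.4 | 0.8 |
| winter | 0.250 | 97.3 | 0 |
| winter | 0.833 | 93.1 | 0 |
| winter | 1.33 | 88.0 | 0.6 |
| winter | 2.00 | 83.0 | 1.0 |
| winter | 3.00 | 75.0 | 0.4 |
| winter | 4.00 | 69.1 | 1.8 |
| winter | 5.00 | 63.1 | 3.4 |

(readings scatter by 0.5 percentage points)

- part of the substrate that has reacted at the end, larch
- part of the substrate that has reacted at the end, oak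
- part of the substrate that has reacted at the end, maple
- what raising the concentration of reagent from its lowest to its highest value here does to the part of the substrate that has reacted (changes below 5 percentage points count as none) (it rises / no change / it falls)

- the earlier runs were read with a standard deviation of 0.5 percentage points

Open a reagent ledger on the winter run, at 5.00 h. Enter one reagent per substrate lost: 4.43 mM. Enter one more per bis adduct: 0.408 mM. Subtract half of these entries from the charge to get the mean ledger reagent, which counts these two uses of reagent and no other, 37.6 mM.

Now count turnovers. One turnover leaves the substrate at 1/e of its charge. Divide the turnovers of the winter run by mean ledger reagent and by time. This gives the turnover constant, 6.81 × 10⁻⁴ M⁻¹ s⁻¹. The part reacted is then one minus the exponential of minus the constant times mean reagent times time.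

Close the books for each flask in two passes. Take the first count at the full charge, enter the substrate lost, and recount at the mean. Larch has a mean of 9.58 mM and gives 20.9%. Oak has 15.0 mM and gives 30.7%. Maple has 23.2 mM and gives 43.3%.

The forecast says “The substrate decay looks first order in reagent”. It gives 20.6%, 30.4% and 42.7%, slightly different from this reckoning, and its trend is: it rises.

    substrate + reagent → mono adduct + by-product (k = 6.90 × 10⁻⁴ M⁻¹ s⁻¹)
    reagent + mono adduct → bis adduct + by-product (k = 2.40 × 10⁻⁴ M⁻¹ s⁻¹)
    reagent + bis adduct → triple product + by-product (k = 6.40 × 10⁻⁵ M⁻¹ s⁻¹)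
    reagent + by-product ⇌ idle adduct, settled at all times (K = 43.0 M⁻¹)
    mono adduct + capture agent → trapped intermediate (k = 0.00120 M⁻¹ s⁻¹)

The flasks give 20.5%, 29.7% and 41.4%; the trend is: it rises, by 21 points. Watch the free reagent. Maple ends with 70% of its charge free, and idle adduct holds 2.39 mM. The mean of maple's free reagent, taken between charge and end, is 22.1 mM, and it counts to 41.8% reacted. The difference in reagent charge is the main reason maple stands above larch: take that difference away and maple gives 20.5% instead of 41.4%. Oak recharged with 42 mM of reagent ends with 70% free, counts to 58.3%, and gives 57.8%. Maple's answer moves by 5 points at 22.0 mM of reagent.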